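**Plan**
- Retrosynthesis: the benzoate, the acetate and the C13 vinyl group come off last; the C2 and C3 acids and the C14 ketone are traced to one ozonolysis, of a temporary cyclohexene ring A (C1–C2=C3–C4–C5–C10) and of an exocyclic C14 methylene.
- Key cut, C8–C9 together with C13–C14: intramolecular [4+2] of a (Z)-2-silyloxy diene C9=C11–C12=C13 on C10 with the ketone-conjugated C8=C14 bond of an α-alkoxyallenyl ketone on C5–C6–C7. The four-atom tether C10–C5–C6–C7 becomes ring B; ring A, absent from the target, holds both arms trans-diequatorial.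
- The triene is cut at C7–C11 of a cyclohexanone (α-ketol cleavage), ring A at C2=C3 (metathesis) and at C10–C1 (conjugate allylation); the first ring comes from an organocatalytic annulation.
- Forward ring order: cyclohexenone, then ring A, then opening of the first ring, then rings B and C together (key step), then cleavage of ring A.
- Stereochemistry: C5 from the amine catalyst; C10 from C5; C8 and C9 from the chair-like cycloaddition geometry; C7 and C11 from hydride delivery by the 8β-hydroxyl; C13 from vinylation anti to the 8β-silyloxy group.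

Key step: step 15

Remark on numbering: locants are those of the 2,3-seco-isopimarane skeleton of the target (acids C2 and C3; C1H2 and CH3 on C10; C4 with its two methyls on C5; ring B = C5–C10; ring C = C8, C9, C11–C14; vinyl C15=C16); α is the face of H-5 and H-9, β the face of the C10 methyl group.
Assumption: 3,3-dimethylpent-4-enal (1) is taken as a purchasable aldehyde.

**Step 1**
Reactants: 1 3,3-dimethylpent-4-enal; 2 but-3-en-2-one
Product: 4 (R)-4-(2-methylbut-3-en-2-yl)cyclohex-2-en-1-one, via Michael adduct keto aldehyde 3 (not isolated)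
Conditions: (S)-2-[methoxy(diphenyl)methyl]pyrrolidine (10 mol%), ethyl 3,4-dihydroxybenzoate (20 mol%), neat, 4 °C; then LiOH (30 mol%), i-PrOH, 0 °C → rt
Reagents that add atoms: none
Why: Enamine-mediated organocatalytic Michael addition of 1 to 2 followed in the same flask by base-induced intramolecular aldol condensation (a Robinson-type annulation) should give the 4-substituted cyclohexenone, the (S)-pyrrolidine shielding one face of the (E)-enamine so that C5 is formed with the R configuration.

**Step 2**
Reactants: 4 (R)-4-(2-methylbut-3-en-2-yl)cyclohex-2-en-1-one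
Product: 5 trimethyl{[(3S,4R)-3-methyl-4-(2-methylbut-3-en-2-yl)cyclohex-1-en-1-yl]oxy}silane
Conditions: Me2CuLi (1.5 equiv), Me3SiCl (3 equiv), THF, −78 → −40 °C
Reagents that add atoms: lithium dimethylcuprate, [Li+].C[Cu-]C; chlorotrimethylsilane, C[Si](C)(C)Cl
Why: Conjugate addition of the Gilman cuprate with in situ silylation of the enolate should place the methyl group on C10 anti to the bulky C5 side chain (a centre that is removed again in step 3) and fix the enol ether regiochemistry for the next step.

**Step 3**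
Reactants: 5 silyl enol ether
Product: 6 (R)-3-methyl-4-(2-methylbut-3-en-2-yl)cyclohex-2-en-1-one
Conditions: Pd(OAc)2 (10 mol%), O2 (1 atm), DMSO, rt
Reagents that add atoms: none
Why: Saegusa–Ito dehydrosilylation (catalytic palladium diacetate reoxidised by O2) should return the enone, now with the C10 methyl group in place and C5 untouched.

**Step 4**
Reactants: 6 (R)-3-methyl-4-(2-methylbut-3-en-2-yl)cyclohex-2-en-1-one
Product: 7 (3R,4R)-3-allyl-3-methyl-4-(2-methylbut-3-en-2-yl)cyclohexan-1-one
Conditions: allyltrimethylsilane (3 equiv), TiCl4 (1.2 equiv), CH2Cl2, −78 → −40 °C; H2O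
Reagents that add atoms: allyltrimethylsilane, C=CC[Si](C)(C)C
Why: Hosomi–Sakurai conjugate allylation, in which the allylsilane should attack the TiCl4-activated enone axially on the face anti to the pseudoaxial 2-methylbut-3-en-2-yl group on C5, creating the quaternary centre C10 with the allyl group (C1–C2) trans to that group.

**Step 5**
Reactants: 7 (3R,4R)-3-allyl-3-methyl-4-(2-methylbut-3-en-2-yl)cyclohexan-1-one
Product: 8 (4aR,8aR)-5,5,8a-trimethyl-3,4,4a,5,8,8a-hexahydronaphthalen-2(1H)-one
Conditions: second-generation Grubbs catalyst RuCl2(=CHPh)(PCy3)(H2IMes) (5 mol%), CH2Cl2 (0.01 M), 40 °C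
Reagents that add atoms: none
Why: Ring-closing olefin metathesis of the allyl and 1,1-dimethylallyl groups, which are trans on adjacent carbons, should close the temporary cyclohexene ring A as a trans-fused bicycle and so lock C6 and C9 in a diequatorial relationship.

**Step 6**
Reactants: 8 bicyclic ketone
Product: 9 (3R,4aR,8aR)-3-hydroxy-5,5,8a-trimethyl-3,4,4a,5,8,8a-hexahydronaphthalen-2(1H)-one (C7 hydroxyl, C11 ketone)
Conditions: KN(SiMe3)2 (1.1 equiv), THF, −78 °C; 2-(phenylsulfonyl)-3-phenyloxaziridine (1.3 equiv), −78 °C; aq. NH4Cl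
Reagents that add atoms: 2-(phenylsulfonyl)-3-phenyloxaziridine, O=S(=O)(c1ccccc1)N1OC1c1ccccc1
Why: Kinetic deprotonation should occur at C7, away from the neopentyl C9 next to the angular methyl group, and electrophilic hydroxylation of the enolate by the N-sulfonyloxaziridine (enolate oxidation) should give the α-hydroxy ketone by axial attack anti to the angular methyl group, a carbinol centre that is lost in step 9.

**Step 7**
Reactants: 9 α-hydroxy ketone
Product: 10 (2S,3R,4aR,8aR)-5,5,8a-trimethyl-2-[(E)-prop-1-en-1-yl]-1,2,3,4,4a,5,8,8a-octahydronaphthalene-2,3-diol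
Conditions: (E)-1-bromoprop-1-ene (2.5 equiv), t-BuLi (5 equiv), Et2O, −78 °C; then 9, THF, −78 → −40 °C; aq. NH4Cl
Reagents that add atoms: (E)-1-bromoprop-1-ene, C/C=C/Br
Why: 1,2-Addition of the configurationally stable (E)-alkenyllithium (two equivalents, the first being consumed by the hydroxyl group) to the C11 ketone should occur from the face remote from the angular methyl group and brings in C12, C13 and the C13 methyl carbon with E geometry, the new carbinol centre being lost in step 9.

**Step 8**
Reactants: 10 diol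
Product: 11 (3S,4aR,8aR)-3-hydroxy-4a,8,8-trimethyl-3-[(E)-prop-1-en-1-yl]-3,4,4a,5,8,8a-hexahydronaphthalen-2(1H)-one (C7 ketone, C11 tertiary alcohol)
Conditions: Dess–Martin periodinane (1.5 equiv), NaHCO3, CH2Cl2, 0 °C → rt
Reagents that add atoms: none
Why: Dess–Martin oxidation should convert the secondary C7 alcohol into the ketone while the tertiary allylic alcohol cannot be oxidised, which turns a possibly trans-diaxial diol into an α-ketol that can be cleaved whatever its configuration.

**Step 9**
Reactants: 11 α-ketol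
Product: 12 2-{(1R,6R)-2,2,6-trimethyl-6-[(E)-2-oxopent-3-en-1-yl]cyclohex-3-en-1-yl}acetic acid
Conditions: H5IO6 (1.5 equiv), THF/H2O (3:1), 0 °C → rt
Reagents that add atoms: water, O
Why: Periodate cleavage of the α-hydroxy ketone (glycol-type cleavage through the cyclic periodate of the ketone hydrate) should break C7–C11 and open the first ring, giving the C11 (E)-enone and the C7 carboxylic acid, while the ring A alkene is inert.

**Step 10**
Reactants: 12 keto acid
Product: 13 N-methoxy-N-methyl-2-{(1R,6R)-2,2,6-trimethyl-6-[(E)-2-oxopent-3-en-1-yl]cyclohex-3-en-1-yl}acetamide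
Conditions: MeNH(OMe)·HCl, N-(3-dimethylaminopropyl)-N′-ethylcarbodiimide hydrochloride, N-methylmorpholine, CH2Cl2, 0 °C → rt
Reagents that add atoms: N,O-dimethylhydroxylamine hydrochloride, CNOC.Cl
Why: Carbodiimide-mediated amidation should give the Weinreb amide, which masks C7 at the acid oxidation level through the next step and later stops organolithium addition at the ketone stage.

**Step 11**
Reactants: 13 Weinreb amide enone
Product: 14 (Z)-silyl dienol ether: 2-{6-[(1Z,3E)-2-(tert-butyldimethylsilyloxy)penta-1,3-dien-1-yl]-2,2,6-trimethylcyclohex-3-en-1-yl}-N-methoxy-N-methylacetamide (5α-H, 10β-CH3, arms trans)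
Conditions: t-BuMe2SiOTf (1.3 equiv), Et3N (2 equiv), CH2Cl2, −78 → 0 °C
Reagents that add atoms: tert-butyldimethylsilyl trifluoromethanesulfonate, CC(C)(C)[Si](C)(C)OS(=O)(=O)C(F)(F)F
Why: Soft enolisation (silyl triflate and amine) of the enone at its only α′ position C9 should give the cross-conjugated 2-silyloxy diene, with Z geometry at C9=C11 because the quaternary C10 avoids the C12 vinyl group (A(1,3) strain), the amide not being enolised under these conditions.

**Step 12**
Reactants: 15 prop-2-yn-1-ol
Product: 16 3-(methoxymethoxy)prop-1-yne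
Conditions: MeOCH2Cl, i-Pr2NEt, CH2Cl2, 0 °C → rt
Reagents that add atoms: chloromethyl methyl ether, COCCl
Why: Williamson-type alkylation of the alcohol by the α-chloro ether gives the methoxymethyl ether.

**Step 13**
Reactants: 16 3-(methoxymethoxy)prop-1-yne
Product: 17 1-(methoxymethoxy)propa-1,2-diene
Conditions: KOt-Bu (20 mol%), THF, rt
Reagents that add atoms: none
Why: Base-catalysed propargyl-to-allenyl isomerisation of the propargyl ether should give the 1-alkoxyallene, conjugation of the oxygen with the allene being the driving force.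

**Step 14**
Reactants: 14 silyl dienol ether Weinreb amide; 17 1-(methoxymethoxy)propa-1,2-diene
Product: 19 allenyl ketone 1-{6-[(1Z,3E)-2-(tert-butyldimethylsilyloxy)penta-1,3-dien-1-yl]-2,2,6-trimethylcyclohex-3-en-1-yl}-3-(methoxymethoxy)penta-3,4-dien-2-one, via 1-lithio-1-(methoxymethoxy)propa-1,2-diene 18 (not isolated)
Conditions: 17 (1.5 equiv), n-BuLi (1.4 equiv), THF, −78 °C; then 14, −78 °C; aq. NH4Cl
Reagents that add atoms: none
Why: α-Lithiation of the alkoxyallene at the oxygen-bearing carbon and acylation of the resulting 18 by the Weinreb amide (nucleophilic acyl substitution through a stable chelated tetrahedral intermediate) should give the α-alkoxyallenyl ketone without over-addition, the silyl dienol ether being inert to the organolithium at −78 °C.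

**Step 15**
Reactants: 19 allenyl ketone triene
Product: 21 tricyclic 7,11-diketone (8β-methoxymethoxy; 13β-methyl; 14-methylene; 9α-H; ring A 2-ene), via cycloadduct silyl enol ether 20 (not isolated)
Conditions: toluene (0.01 M), 2,6-di-tert-butyl-4-methylphenol (5 mol%), 100 °C; then THF, 1 M aq. HCl, 0 °C
Reagents that add atoms: none
Why: Heating 19 should bring about a concerted but asynchronous thermal type 1 intramolecular Diels–Alder reaction in which the (Z)-2-silyloxy diene C9=C11–C12=C13 adds suprafacially across the ketone-conjugated C8=C14 bond of the α-alkoxyallenyl ketone, whose sp-hybridised C14 keeps the bond-forming site at C13 uncrowded; the closest known reaction types are the thermal cyclisation of deca-1,7,9-trien-3-ones and the Diels–Alder addition of allenyl ketones to 2-silyloxy dienes. Ring C is closed as the [4+2] ring by both new bonds, and ring B as the six-membered ring of the four-atom tether C10–C5–C6–C7 through the C8–C9 bond in a chair-like arrangement. C8 and C9 are set together under the control of the temporary ring A, which holds C9 and C6 trans-diequatorial with the C10 methyl group axial: the chair with C11 and C14 both equatorial keeps the bulky C5 on the hydrogen side of the C9=C11 bond and gives the trans B/C fusion (9α-H, 8β-oxygen), whereas the chair that would put C14 axial runs into the C10 methyl group, and C13 receives its methyl group cis to C10 because the (E)-methyl group and C10 are both outside substituents of the diene. The step needs periselectivity and a regiochemistry that runs against the electronic bias of the diene (C9 towards C14), and the short tether secures both, since the other pairing would need a bridged seven-membered ring; heat alone is used because a Lewis acid would open a stepwise Mukaiyama–Michael attack at C14. The allene leaves C14 as an exocyclic methylene, the latent ketone, and the dilute acid added at the end only hydrolyses the silyl enol ether to the C11 ketone.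

**Step 16**
Reactants: 21 tricyclic 7,11-diketone methoxymethyl ether
Product: 22 8β-hydroxy-13β-methyl-14-methylene tricyclic 7,11-dione
Conditions: Me2BBr (2.5 equiv), CH2Cl2, −78 °C; then THF/aq. NaHCO3, 0 °C
Reagents that add atoms: none
Why: Cleavage of the methoxymethyl ether with dimethylboron bromide at −78 °C (Lewis acid-assisted acetal cleavage) should free the tertiary 8β-hydroxyl under conditions too mild for β-elimination or retro-aldol reaction of the β-oxygenated C11 ketone.

**Step 17**
Reactants: 22 8β-hydroxy 7,11-dione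
Product: 23 7α,8β,11α-triol (13β-methyl, 14-methylene, ring A 2-ene)
Conditions: Me4NBH(OAc)3 (6 equiv), MeCN/AcOH (1:1), −30 → −20 °C
Reagents that add atoms: none
Why: Evans–Saksena reduction, in which the 8β-hydroxyl binds the triacetoxyborohydride and delivers hydride intramolecularly to the β face of both the α-ketone C7 and the β-ketone C11 (1,3-diaxial delivery across ring C), should give the 7α- and 11α-alcohols, both anti to O-8, in one operation.

**Step 18**
Reactants: 23 triol
Product: 24 7α,8β,11α-tris(triethylsilyl) ether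
Conditions: Et3SiOTf (4.5 equiv), 2,6-lutidine (6 equiv), CH2Cl2, 0 °C → rt
Reagents that add atoms: triethylsilyl trifluoromethanesulfonate, CC[Si](CC)(CC)OS(=O)(=O)C(F)(F)F
Why: Silylation with the silyl triflate should cap all three hydroxyls, the tertiary one included, which protects them through the oxidations and places a bulky group on the β face next to C14 for step 22.

**Step 19**
Reactants: 24 tris(triethylsilyl) ether
Product: 25 2,3-seco 14-ketone 2,3-dialdehyde
Conditions: O3, CH2Cl2/MeOH (4:1), −78 °C; Me2S, −78 °C → rt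
Reagents that add atoms: ozone, [O-][O+]=O
Why: Ozonolysis with reductive work-up should cleave the two remaining alkenes at once, turning the exocyclic methylene into the C14 ketone and the temporary ring A into the C2 and C3 aldehydes.

**Step 20**
Reactants: 25 keto dialdehyde
Product: 26 2,3-seco 14-ketone 2,3-dioic acid
Conditions: NaClO2, NaH2PO4, 2-methylbut-2-ene, t-BuOH/H2O, 0 °C → rt
Reagents that add atoms: sodium chlorite, [Na+].[O-]Cl=O
Why: Pinnick oxidation should convert both aldehydes, the neopentyl one included, into the carboxylic acids without touching the ketone or the silyl ethers.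

**Step 21**
Reactants: 26 diacid
Product: 27 bis(4-methoxybenzyl) ester
Conditions: 4-methoxybenzyl chloride (2.5 equiv), Cs2CO3 (1.2 equiv), DMF, rt
Reagents that add atoms: 4-methoxybenzyl chloride, COc1ccc(CCl)cc1
Why: O-Alkylation of the dicarboxylate by the benzylic chloride (SN2) should give the diester even at the hindered C3 carboxylate, because the reaction takes place at the benzylic carbon.

**Step 22**
Reactants: 27 bis(4-methoxybenzyl) ester 14-ketone
Product: 28 13α-vinyl-13β-methyl 14-ketone
Conditions: bromoethene (1 M in THF, 3 equiv), Pd2(dba)3 (dba = dibenzylideneacetone, 5 mol%), P(t-Bu)3 (12 mol%), LiN(SiMe3)2 (1.2 equiv), toluene, rt → 50 °C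
Reagents that add atoms: bromoethene, C=CBr
Why: Palladium-catalysed α-vinylation of the ketone enolate (oxidative addition of bromoethene to zerovalent palladium, enolate transmetalation and reductive elimination) should create the quaternary centre C13, C14 being enolisable only towards C13, and the vinyl group should enter on the α face because the β face is blocked by the syn-axial 8β-triethylsilyloxy group, which leaves the methyl group β.

**Step 23**
Reactants: 28 tris(triethylsilyl) ether
Product: 29 7α,8β,11α-triol bis(4-methoxybenzyl) ester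
Conditions: HF·pyridine, pyridine, THF, 0 °C → rt
Reagents that add atoms: none
Why: Fluoride-mediated desilylation should remove the three triethylsilyl groups while the esters, the ketone and the vinyl group are unaffected.

**Step 24**
Reactants: 29 triol
Product: 30 11α-benzoate
Conditions: PhCOCl (1.2 equiv), pyridine, 4-(dimethylamino)pyridine (cat.), CH2Cl2, −20 → 0 °C
Reagents that add atoms: benzoyl chloride, O=C(Cl)c1ccccc1
Why: Acylation under nucleophilic catalysis should take place selectively at the equatorial secondary 11α-hydroxyl, the axial 7α-hydroxyl next to the quaternary C8 and the tertiary 8β-hydroxyl being much slower.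

**Step 25**
Reactants: 30 11α-benzoate
Product: 31 7α-acetate 11α-benzoate bis(4-methoxybenzyl) ester
Conditions: Ac2O, Et3N, 4-(dimethylamino)pyridine (cat.), CH2Cl2, rt
Reagents that add atoms: acetic anhydride, CC(=O)OC(C)=O
Why: 4-(Dimethylamino)pyridine-catalysed acetylation should esterify the remaining secondary 7α-hydroxyl and leave the tertiary α-ketol hydroxyl free.

**Step 26**
Reactants: 31 protected diester
Product: 32 target diacid
Conditions: CF3CO2H, anisole, CH2Cl2, 0 °C
Reagents that add atoms: none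
Why: Acidolysis of the 4-methoxybenzyl esters (SN1 cleavage, the benzylic cation being trapped by anisole) should free both acids without touching the benzoate, the acetate, the tertiary α-ketol or the vinyl group.

**Compound list**
1 | 3,3-dimethylpent-4-enal | C=CC(C)(C)CC=O | starting material
2 | but-3-en-2-one | CC(=O)C=C | starting material
3 | (S)-2-(2-methylbut-3-en-2-yl)-5-oxohexanal | CC(=O)CC[C@H](C=O)C(C)(C)C=C | intermediate
4 | (R)-4-(2-methylbut-3-en-2-yl)cyclohex-2-en-1-one | O=C1C=C[C@H](C(C)(C)C=C)CC1 | intermediate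
5 | trimethyl{[(3S,4R)-3-methyl-4-(2-methylbut-3-en-2-yl)cyclohex-1-en-1-yl]oxy}silane | C[Si](C)(C)OC1=C[C@@H](C)[C@H](C(C)(C)C=C)CC1 | intermediate
6 | (R)-3-methyl-4-(2-methylbut-3-en-2-yl)cyclohex-2-en-1-one | O=C1C=C(C)[C@H](C(C)(C)C=C)CC1 | intermediate
7 | (3R,4R)-3-allyl-3-methyl-4-(2-methylbut-3-en-2-yl)cyclohexan-1-one | O=C1C[C@@](C)(CC=C)[C@H](C(C)(C)C=C)CC1 | intermediate
8 | (4aR,8aR)-5,5,8a-trimethyl-3,4,4a,5,8,8a-hexahydronaphthalen-2(1H)-one | O=C1C[C@@]2(C)CC=CC(C)(C)[C@@H]2CC1 | intermediate
9 | (3R,4aR,8aR)-3-hydroxy-5,5,8a-trimethyl-3,4,4a,5,8,8a-hexahydronaphthalen-2(1H)-one | O=C1C[C@@]2(C)CC=CC(C)(C)[C@@H]2C[C@H]1O | intermediate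
10 | (2S,3R,4aR,8aR)-5,5,8a-trimethyl-2-[(E)-prop-1-en-1-yl]-1,2,3,4,4a,5,8,8a-octahydronaphthalene-2,3-diol | C/C=C/[C@@]1(O)C[C@@]2(C)CC=CC(C)(C)[C@@H]2C[C@H]1O | intermediate
11 | (3S,4aR,8aR)-3-hydroxy-4a,8,8-trimethyl-3-[(E)-prop-1-en-1-yl]-3,4,4a,5,8,8a-hexahydronaphthalen-2(1H)-one | C/C=C/[C@@]1(O)C[C@@]2(C)CC=CC(C)(C)[C@@H]2CC1=O | intermediate
12 | 2-{(1R,6R)-2,2,6-trimethyl-6-[(E)-2-oxopent-3-en-1-yl]cyclohex-3-en-1-yl}acetic acid | C/C=C/C(=O)C[C@@]1(C)CC=CC(C)(C)[C@@H]1CC(=O)O | intermediate
13 | N-methoxy-N-methyl-2-{(1R,6R)-2,2,6-trimethyl-6-[(E)-2-oxopent-3-en-1-yl]cyclohex-3-en-1-yl}acetamide | C/C=C/C(=O)C[C@@]1(C)CC=CC(C)(C)[C@@H]1CC(=O)N(C)OC | intermediate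
14 | 2-{6-[(1Z,3E)-2-(tert-butyldimethylsilyloxy)penta-1,3-dien-1-yl]-2,2,6-trimethylcyclohex-3-en-1-yl}-N-methoxy-N-methylacetamide (5α-H, 10β-CH3, arms trans) | C/C=C/C(O[Si](C)(C)C(C)(C)C)=C/[C@@]1(C)CC=CC(C)(C)[C@@H]1CC(=O)N(C)OC | intermediate
15 | prop-2-yn-1-ol | C#CCO | starting material
16 | 3-(methoxymethoxy)prop-1-yne | C#CCOCOC | intermediate
17 | 1-(methoxymethoxy)propa-1,2-diene | C=C=COCOC | intermediate
18 | 1-lithio-1-(methoxymethoxy)propa-1,2-diene | [Li]C(OCOC)=C=C | intermediate
19 | 1-{6-[(1Z,3E)-2-(tert-butyldimethylsilyloxy)penta-1,3-dien-1-yl]-2,2,6-trimethylcyclohex-3-en-1-yl}-3-(methoxymethoxy)penta-3,4-dien-2-one (5α-H, 10β-CH3, arms trans) | C/C=C/C(O[Si](C)(C)C(C)(C)C)=C/[C@@]1(C)CC=CC(C)(C)[C@@H]1CC(=O)C(OCOC)=C=C | intermediate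
20 | tricyclic cycloadduct: 11-(tert-butyldimethylsilyloxy)-11-ene, 7-ketone, 8β-methoxymethoxy, 9α-H, 13β-methyl, 14-methylene, ring A 2-ene | C[C@@H]1C=C(O[Si](C)(C)C(C)(C)C)[C@@H]2[C@@]3(C)CC=CC(C)(C)[C@@H]3CC(=O)[C@@]2(OCOC)C1=C | intermediate
21 | tricyclic 7,11-dione: 8β-methoxymethoxy, 9α-H, 13β-methyl, 14-methylene, ring A 2-ene | C[C@@H]1CC(=O)[C@@H]2[C@@]3(C)CC=CC(C)(C)[C@@H]3CC(=O)[C@@]2(OCOC)C1=C | intermediate
22 | 8β-hydroxy tricyclic 7,11-dione (13β-methyl, 14-methylene, ring A 2-ene) | C[C@@H]1CC(=O)[C@@H]2[C@@]3(C)CC=CC(C)(C)[C@@H]3CC(=O)[C@@]2(O)C1=C | intermediate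
23 | tricyclic 7α,8β,11α-triol (13β-methyl, 14-methylene, ring A 2-ene) | C[C@@H]1C[C@@H](O)[C@@H]2[C@@]3(C)CC=CC(C)(C)[C@@H]3C[C@@H](O)[C@@]2(O)C1=C | intermediate
24 | 7α,8β,11α-tris(triethylsilyl) ether of 23 | C[C@@H]1C[C@@H](O[Si](CC)(CC)CC)[C@@H]2[C@@]3(C)CC=CC(C)(C)[C@@H]3C[C@@H](O[Si](CC)(CC)CC)[C@@]2(O[Si](CC)(CC)CC)C1=C | intermediate
25 | 2,3-seco 2,3-dialdehyde: 7α,8β,11α-tris(triethylsilyloxy)-13β-methyl-14-ketone | C[C@@H]1C[C@@H](O[Si](CC)(CC)CC)[C@@H]2[C@@](C)(CC=O)[C@H](C(C)(C)C=O)C[C@@H](O[Si](CC)(CC)CC)[C@@]2(O[Si](CC)(CC)CC)C1=O | intermediate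
26 | 2,3-seco 2,3-dioic acid: 7α,8β,11α-tris(triethylsilyloxy)-13β-methyl-14-ketone | C[C@@H]1C[C@@H](O[Si](CC)(CC)CC)[C@@H]2[C@@](C)(CC(=O)O)[C@H](C(C)(C)C(=O)O)C[C@@H](O[Si](CC)(CC)CC)[C@@]2(O[Si](CC)(CC)CC)C1=O | intermediate
27 | bis(4-methoxybenzyl) ester of 26 | C[C@@H]1C[C@@H](O[Si](CC)(CC)CC)[C@@H]2[C@@](C)(CC(=O)OCc3ccc(OC)cc3)[C@H](C(C)(C)C(=O)OCc3ccc(OC)cc3)C[C@@H](O[Si](CC)(CC)CC)[C@@]2(O[Si](CC)(CC)CC)C1=O | intermediate
28 | 13α-vinyl-13β-methyl 14-ketone, tris(triethylsilyl) ether, bis(4-methoxybenzyl) ester | C=C[C@@]1(C)C[C@@H](O[Si](CC)(CC)CC)[C@@H]2[C@@](C)(CC(=O)OCc3ccc(OC)cc3)[C@H](C(C)(C)C(=O)OCc3ccc(OC)cc3)C[C@@H](O[Si](CC)(CC)CC)[C@@]2(O[Si](CC)(CC)CC)C1=O | intermediate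
29 | 7α,8β,11α-triol bis(4-methoxybenzyl) ester | C=C[C@@]1(C)C[C@@H](O)[C@@H]2[C@@](C)(CC(=O)OCc3ccc(OC)cc3)[C@H](C(C)(C)C(=O)OCc3ccc(OC)cc3)C[C@@H](O)[C@@]2(O)C1=O | intermediate
30 | 11α-benzoate 7α,8β-diol bis(4-methoxybenzyl) ester | C=C[C@@]1(C)C[C@@H](OC(=O)c3ccccc3)[C@@H]2[C@@](C)(CC(=O)OCc3ccc(OC)cc3)[C@H](C(C)(C)C(=O)OCc3ccc(OC)cc3)C[C@@H](O)[C@@]2(O)C1=O | intermediate
31 | 7α-acetate 11α-benzoate bis(4-methoxybenzyl) ester | C=C[C@@]1(C)C[C@@H](OC(=O)c3ccccc3)[C@@H]2[C@@](C)(CC(=O)OCc3ccc(OC)cc3)[C@H](C(C)(C)C(=O)OCc3ccc(OC)cc3)C[C@@H](OC(C)=O)[C@@]2(O)C1=O | intermediate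
32 | CNP0315860.1 (7α-acetoxy-11α-benzoyloxy-8β-hydroxy-14-oxo-2,3-seco-isopimar-15-ene-2,3-dioic acid) | C=C[C@@]1(C)C[C@@H](OC(=O)c2ccccc2)[C@@H]2[C@@](C)(CC(=O)O)[C@H](C(C)(C)C(=O)O)C[C@@H](OC(C)=O)[C@@]2(O)C1=O | target

**Count**
Total step count: 26. Longest linear sequence: 24 steps (steps 1–11 and 14–26); steps 12 and 13 make the allene.

**Steps most likely to fail**

Step 15. The cycloaddition runs against the electronic bias of the diene and needs heat, so ring B may close through the other chair, in which the tether carbonyl lies under the diene (cis B/C fusion). The fallback sets C9 by equilibration instead of by the cycloaddition. It sets out from 19: the same heating would give the cis-fused silyl enol ether F1, and the acidic work-up the cis-fused diketone F2 (9β-H, 13α-methyl). F2 is treated with 1,8-diazabicyclo[5.4.0]undec-7-ene (cat.) in toluene at room temperature, which should epimerise C9 through the C11 enolate to the trans-fused diketone F3, the 13-epimer of 21. F3 is carried through the operations of steps 16 to 21 unchanged: the hydroxy diketone F4, the triol F5, the tris(triethylsilyl) ether F6, the keto dialdehyde F7, the diacid F8 and the bis(4-methoxybenzyl) ester F9. The enolate of F9 formed in step 22 is the same as that of 27, so the route is rejoined at 28.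

Step 22. The congested tetrasubstituted enolate may fail to couple (slow transmetalation or reductive elimination at a carbon flanked by a quaternary-substituted carbonyl). The fallback uses a vinyl cation equivalent in a conjugate addition. It sets out from 27: the potassium enolate (KN(SiMe3)2, THF, −78 °C) is added to phenyl vinyl sulfoxide, again on the α face, to give the γ-keto sulfoxide F10 (mixture at sulfur). Thermal syn-elimination of the sulfoxide (toluene, CaCO3, 110 °C) then gives 28.

Step 4. The allylsilane may not reach the β-carbon next to the tert-alkyl side chain (no reaction, or protodesilylation of the reagent). The fallback is a carbonyl addition followed by a [3,3]-sigmatropic transfer. It sets out from 6: allylmagnesium bromide adds 1,2 to the unhindered carbonyl to give the tertiary allylic alcohol F11 (the epimer with the allyl group anti to the side chain, separated by chromatography). Anionic oxy-Cope rearrangement (KH, 18-crown-6, THF, 0 °C → rt) moves the allyl group suprafacially from C11 to C10 on the face anti to the side chain, and protonation of the enolate gives 7.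

**Further compounds**
F1 | step 15 | cis-fused cycloadduct silyl enol ether (9β-H, 13α-methyl) | C[C@H]1C=C(O[Si](C)(C)C(C)(C)C)[C@H]2[C@@]3(C)CC=CC(C)(C)[C@@H]3CC(=O)[C@@]2(OCOC)C1=C
F2 | step 15 | cis-fused 7,11-diketone (9β-H, 13α-methyl) | C[C@H]1CC(=O)[C@H]2[C@@]3(C)CC=CC(C)(C)[C@@H]3CC(=O)[C@@]2(OCOC)C1=C
F3 | step 15 | 13-epimer of 21 (9α-H, 13α-methyl) | C[C@H]1CC(=O)[C@@H]2[C@@]3(C)CC=CC(C)(C)[C@@H]3CC(=O)[C@@]2(OCOC)C1=C
F4 | step 15 | 13-epimer of 22 | C[C@H]1CC(=O)[C@@H]2[C@@]3(C)CC=CC(C)(C)[C@@H]3CC(=O)[C@@]2(O)C1=C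
F5 | step 15 | 13-epimer of 23 | C[C@H]1C[C@@H](O)[C@@H]2[C@@]3(C)CC=CC(C)(C)[C@@H]3C[C@@H](O)[C@@]2(O)C1=C
F6 | step 15 | 13-epimer of 24 | C[C@H]1C[C@@H](O[Si](CC)(CC)CC)[C@@H]2[C@@]3(C)CC=CC(C)(C)[C@@H]3C[C@@H](O[Si](CC)(CC)CC)[C@@]2(O[Si](CC)(CC)CC)C1=C
F7 | step 15 | 13-epimer of 25 | C[C@H]1C[C@@H](O[Si](CC)(CC)CC)[C@@H]2[C@@](C)(CC=O)[C@H](C(C)(C)C=O)C[C@@H](O[Si](CC)(CC)CC)[C@@]2(O[Si](CC)(CC)CC)C1=O
F8 | step 15 | 13-epimer of 26 | C[C@H]1C[C@@H](O[Si](CC)(CC)CC)[C@@H]2[C@@](C)(CC(=O)O)[C@H](C(C)(C)C(=O)O)C[C@@H](O[Si](CC)(CC)CC)[C@@]2(O[Si](CC)(CC)CC)C1=O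
F9 | step 15 | 13-epimer of 27 | C[C@H]1C[C@@H](O[Si](CC)(CC)CC)[C@@H]2[C@@](C)(CC(=O)OCc3ccc(OC)cc3)[C@H](C(C)(C)C(=O)OCc3ccc(OC)cc3)C[C@@H](O[Si](CC)(CC)CC)[C@@]2(O[Si](CC)(CC)CC)C1=O
F10 | step 22 | 13α-[2-(phenylsulfinyl)ethyl]-13β-methyl 14-ketone (γ-keto sulfoxide) | O=S(c4ccccc4)CC[C@@]1(C)C[C@@H](O[Si](CC)(CC)CC)[C@@H]2[C@@](C)(CC(=O)OCc3ccc(OC)cc3)[C@H](C(C)(C)C(=O)OCc3ccc(OC)cc3)C[C@@H](O[Si](CC)(CC)CC)[C@@]2(O[Si](CC)(CC)CC)C1=O
F11 | step 4 | 1-allyl-3-methyl-4-(2-methylbut-3-en-2-yl)cyclohex-2-en-1-ol (allyl anti to the side chain) | C=CC[C@@]1(O)C=C(C)[C@H](C(C)(C)C=C)CC1
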